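In the early hours J takes up G with a half-life of 1.1 h by the forward step alone, with the other concentrations as charged, far shorter than the run, so the catalyst soon divides between J and L, and Q begins to fall.

Q 1.3 M; G 1.20 equiv; J 2.5 mol%; time 4.0 d; volume of the second phase over the first 2.0

- amount of Z and E together at 4.0 d, in percent of the Q charged
- the change that raises the amount of Z and E together at 4.0 d, in percent of the Q charged most ("none" if none brings more than 2 percentage points) (beta / theta / gamma / none)
- amount of Z and E together at 4.0 d, in percent of the Q charged, after theta

- beta: doubling the amount of G, all else as stated
- theta: doubling the solubility in step 4, all else as stated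
- gamma: doubling the dissolution coefficient of step 4, all else as stated

- for Z the E are counted in
- in the second phase: G, X; everything else is in the first
- charges count per volume of the first phase; a concentration in a rate is the amount of a species over the volume of its own phase; every rate counts per litre of the first phase
- as a solid, counted per litre of solution: E
- run time (flask): 4.0 d

    J + G ⇌ L + X (K1 = 15, k1 = 0.013 /M/min)
    Q + L → Z + J (k2 = 0.0057 /M/min)
    L → D (k3 = 1.3 × 10⁻⁴ /min)
    E ⇌ Z, rate k4*(cs4 - [Z]) while solid is left; crystals form when [Z] > cs4 (cs4 = 1.2 M, k4 = 0.015 /min)

I reckon with two times. τQ is the time in which Q falls by one unit of ln if the whole catalyst charge stands as L. τD is the mean life of L.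

τQ = 3.75 d
τD = 5.34 d

ln Q falls at a rate proportional to L, and D grows at a rate proportional to L. So ln(Q at start / Q now) = B·d, where d is the share of catalyst turned to D and the catalyst dose B = τD/τQ.

B = 1.43

For d, I replace the curve by its mean. L stands in a quasi-steady state: J goes to L at 0.0101 /min by step 1, and L returns to J at 0.00741 /min by step 2, both as charged. I hold the share f of L among J and L fixed at that value.

f = 0.578
d = 35.1%
y = 39.4%

With d at its full value, my reckoning gives Z of 0.987 M, less than the solubility 1.2 M. So I expect no E, and nothing from theta or gamma. In my reckoning beta raises f to 0.732 and y to 45.2%.

The forecast gives 39.3%, beta and 39.3% after theta, and says “no crystals form and theta and gamma change nothing”.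

The flask gives 39.1%, beta with a gain of 6.9 percentage points, and 39.1% after theta.

In this flask, turnover ran while J and L dwindled: by 4.00 d, D stood at 34.8% and Q at 60.9%, with E at 0%. By 40.0 d, D stood at 98.9% and Q at 24.4%. The dose applied to these D readings gives Q of 60.8% and 24.3%.

In the neighbour flask with 4.2 mol% of J, the dose becomes 2.39. At the same d, that gives y = 56.8%. The simulation gives 56.6%.

The numbers of this flask come from no measurement.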